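I had 4 questions to answer on 3 flasks, with 2 earlier runs to go on.

| flask | starting material | first nucleophile | gas | remark | time |
|---|---|---|---|---|---|
| spring | 0.24 M | 0.36 M | 11 mM (held) | run made earlier |  |
| dusk | 0.24 M | 0.18 M | 11 mM (held) | run made earlier |  |
| Tuesday's | 0.24 M (fed, over 4.0 d) | 0.360 M | 11 mM (held) | all else is in the flask from the start; the feed brings no volume worth counting | 6.0 d |
| Wednesday's | 0.24 M | 0.360 M (fed, over 4.0 d) | 11 mM (held) | all else is in the flask from the start; the feed brings no volume worth counting | 6.0 d |
| Sunday's | 0.24 M | 0.360 M | 11 mM (held) | everything together at the start | 6.0 d |

- spring (time / d: target / %): 0.250: 53.9; 0.417: 54.7; 0.625: 55.7; 1.04: 53.3; 1.67: 55.1; 2.50: 54.5; 4.00: 54.4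
- dusk (time / h: target / %): 6.00: 36.0; 12.0: 34.1; 20.0: 35.0; 25.0: 35.9; 30.0: 34.5; 40.0: 34.5

(each reading ± 1 percentage point)

* the flask with the highest amount of target, in percent of the starting material charged ("all alike" if they lie within 1.5 percentage points) (Tuesday's / Wednesday's / Sunday's / all alike)
* final target, as a percentage of the starting material charged, in Tuesday's
* final target, as a percentage of the starting material charged, in Wednesday's
* final target, as a percentage of the starting material charged, in Sunday's

- the earlier runs were read with a standard deviation of 1 percentage point
- at the start none of the gas is in solution
- a reading or a percentage of target counts all its forms, free or not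

Both runs lie flat from the first reading, at 54.5% in spring and 35.0% at dusk. I assumed that target takes the share N/(N+K) of the starting material reacting, N being the first nucleophile's concentration at that moment. Following N down through each run gave 0.242 M from spring and 0.248 M from dusk. I carried 0.245 M as K, the half-share level: the concentration of first nucleophile at which half of the reacting starting material becomes target, a selectivity factor in concentration units.

Sunday's repeats spring's recipe, so I expected 54.5%. The assumed share has no term in the starting material's concentration, so I put Tuesday's near it too.

For Wednesday's, I estimated the starting material's lifetime τ at 2.00 h, a third of the 6.00 h of the first dusk reading, which already lay on the plateau, and far shorter than the feed. With feed rate f, the target share is then about fτ/K, which gave an estimate of 3.06%.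

The forecast gave all alike, with 54.5% for Tuesday's, 5% for Wednesday's, above my estimate, and 54.5% for Sunday's, holding that “slow feeding changes nothing”.

The flasks gave 25.2% in Tuesday's, 0.766% in Wednesday's and 54.4% in Sunday's, so Sunday's held the most.

    starting material → intermediate (k = 4.25 × 10⁻⁴ /s)
    first nucleophile + intermediate → target (k = 0.00641 /M/s)
    second nucleophile + intermediate → other capture product (k = 0.497 /M/s)
    intermediate → solvolysis product (k = 0.00151 /s)
    second nucleophile + target ⇌ idle adduct, settled at all times (K = 1770 /M)
    gas ⇌ second nucleophile, rate k6*(csat - [second nucleophile]) (kL = 4.02 × 10⁻⁴ /s)

Tuesday's, with second nucleophile at 0.00961 M after 3.00 d, ended with 56.8% of other capture product, against 1.36% in Sunday's. With τ now the inverse of the first step's constant 4.25 × 10⁻⁴ /s, fτ/K gives 1.00% for Wednesday's, above the 0.766% it gave. The neighbouring flask is Wednesday's with 0.14 M of first nucleophile fed over the same 4.0 d. There the same reckoning gives 0.389%. That flask ended at 0.298% of target, with 99.5% of its first nucleophile unbound.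

(The numbers in the tables are simulated with constants of no real substance; scatter was added.)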